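**Plan**
The only ring (C8–C12, prostanoid numbering) is cut last at C9–C10: the C9 ketone, the chlorine-bearing C10 and the C11 methine are read as an aldehyde C9–H added across a C10≡C11 chloroalkyne that sits on the quaternary carbinol carbon C12 next to C8.
Earlier cuts, working back along the open chain: C10≡C11 (one-carbon homologation of a lactone-derived C11 aldehyde), C3–C4 (radical addition of a C4 iodide to methyl acrylate), C12–O and C12–C13 (hydroxylation and allylation of a γ-lactone enolate), C8–C12 (vinyl opening of an epoxy alcohol), C7=C8 (Wittig).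
Forward order: L-threitol acetonide (C4–C7) → allylic alcohol → epoxy alcohol → vinyl at C8 → cis γ-lactone (O7–C11) → octenyl then hydroxyl at C12 → alkyne → iodide, triacetate, acrylate chain → chloroalkyne → C9 aldehyde → ring closure → desilylation.
Stereochemistry: C5 and C6 from L-tartaric acid (as the threitol acetonide); C7 from the Sharpless epoxidation; C8 by SN2 inversion in the epoxide opening; C12 by hydroxylation of the lactone enolate on the face away from the cis substituents at C8 and C7; the Z-alkene from (Z)-oct-2-en-1-ol.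
Key step: step 22

Remark: prostanoid numbering (C1 ester carbon to C20) is used for every intermediate. Open-chain intermediates are named as 9,10-secoprostanes (C9–C10 bond missing, C9 a one-carbon branch on C8), and as 1,2,3-trinor compounds (C4–C20) before the acrylate is attached. PMB = 4-methoxybenzyl, TBDPS = tert-butyldiphenylsilyl, TBS = tert-butyldimethylsilyl. The C12 oxygen is assumed to be best carried through the ring closure as its TBS ether, so that the primary TBDPS ether at C9 can be cleaved beside it. CIP letters are quoted only where they were worked out for the compound at hand; from the step in which it is made, each of C5–C8 and C12 has the spatial arrangement of the target.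

Step 1
Reactants: 1 (4S,5S)-2,2-dimethyl-1,3-dioxolane-4,5-dimethanol (2,3-O-isopropylidene-L-threitol)
Product: 2 [(4S,5S)-5-{[(4-methoxybenzyl)oxy]methyl}-2,2-dimethyl-1,3-dioxolan-4-yl]methanol
Conditions: NaH (1.0 equiv), 4-methoxybenzyl chloride (1.0 equiv), DMF, 0 °C to rt
Reagents that add atoms: 4-methoxybenzyl chloride, COc1ccc(CCl)cc1
Why: Williamson etherification of the mono-alkoxide; the diol is C2-symmetric, so either hydroxyl gives the same mono-PMB ether and the tartrate-derived centres (C5 and C6) are untouched.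

Step 2
Reactants: 2 [(4S,5S)-5-{[(4-methoxybenzyl)oxy]methyl}-2,2-dimethyl-1,3-dioxolan-4-yl]methanol
Product: 4 ethyl (2E)-3-[(4S,5S)-5-{[(4-methoxybenzyl)oxy]methyl}-2,2-dimethyl-1,3-dioxolan-4-yl]prop-2-enoate, via aldehyde 3 (not isolated)
Conditions: (COCl)2, DMSO, CH2Cl2, −78 °C; Et3N; then Ph3P=CHCO2Et, −78 °C to rt
Reagents that add atoms: ethyl (triphenylphosphoranylidene)acetate, CCOC(=O)C=P(c1ccccc1)(c1ccccc1)c1ccccc1
Why: Swern oxidation followed in the same flask by Wittig olefination with the stabilised ylide should give the E-enoate (C7=C8 plus C9), the α-alkoxy aldehyde never being isolated and sitting in its more stable trans-dioxolane form.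

Step 3
Reactants: 4 ethyl (2E)-3-[(4S,5S)-5-{[(4-methoxybenzyl)oxy]methyl}-2,2-dimethyl-1,3-dioxolan-4-yl]prop-2-enoate
Product: 5 (2E)-3-[(4S,5S)-5-{[(4-methoxybenzyl)oxy]methyl}-2,2-dimethyl-1,3-dioxolan-4-yl]prop-2-en-1-ol
Conditions: iBu2AlH (2.2 equiv), CH2Cl2, −78 °C
Reagents that add atoms: none
Why: 1,2-reduction of a conjugated ester by the aluminium hydride at low temperature is the standard route to an E-allylic alcohol and leaves alkene geometry, acetonide and PMB ether alone.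

Step 4
Reactants: 5 (2E)-3-[(4S,5S)-5-{[(4-methoxybenzyl)oxy]methyl}-2,2-dimethyl-1,3-dioxolan-4-yl]prop-2-en-1-ol
Product: 6 {(2S,3R)-3-[(4R,5S)-5-{[(4-methoxybenzyl)oxy]methyl}-2,2-dimethyl-1,3-dioxolan-4-yl]oxiran-2-yl}methanol
Conditions: Ti(OiPr)4 (0.2 equiv), L-(+)-diethyl tartrate (0.24 equiv), t-BuOOH (2 equiv, isooctane), 4 Å molecular sieves, CH2Cl2, −20 °C
Reagents that add atoms: tert-butyl hydroperoxide, CC(C)(C)OO
Why: Sharpless asymmetric epoxidation, in which the Ti(OiPr)4–L-(+)-tartrate catalyst should deliver oxygen to the alkene face that makes C8 (S) and C7 (R) (the facial sense that gives 2S,3S epoxides from simple E-allylic alcohols), reagent control outweighing the small bias of the dioxolane centre.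

Step 5
Reactants: 6 {(2S,3R)-3-[(4R,5S)-5-{[(4-methoxybenzyl)oxy]methyl}-2,2-dimethyl-1,3-dioxolan-4-yl]oxiran-2-yl}methanol
Product: 7 (1R,2R)-2-(hydroxymethyl)-1-[(4S,5S)-5-{[(4-methoxybenzyl)oxy]methyl}-2,2-dimethyl-1,3-dioxolan-4-yl]but-3-en-1-ol
Conditions: vinylmagnesium bromide (4 equiv), CuBr·SMe2 (0.2 equiv), THF/Et2O, −30 to 0 °C
Reagents that add atoms: vinylmagnesium bromide, C=C[Mg]Br
Why: copper-catalysed Grignard opening of a 2,3-epoxy alcohol should occur at C8, because C7 is deactivated and shielded by the adjacent dioxolane carbon and oxygen; backside attack inverts C8 and places the vinyl group (C12 and C11) anti to the C7 hydroxyl, which keeps its oxygen and configuration.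

Step 6
Reactants: 7 (1R,2R)-2-(hydroxymethyl)-1-[(4S,5S)-5-{[(4-methoxybenzyl)oxy]methyl}-2,2-dimethyl-1,3-dioxolan-4-yl]but-3-en-1-ol
Product: 8 (1R,2R)-2-({[tert-butyl(diphenyl)silyl]oxy}methyl)-1-[(4S,5S)-5-{[(4-methoxybenzyl)oxy]methyl}-2,2-dimethyl-1,3-dioxolan-4-yl]but-3-en-1-ol
Conditions: TBDPSCl (1.05 equiv), imidazole, CH2Cl2, 0 °C
Reagents that add atoms: tert-butyl(chloro)diphenylsilane, CC(C)(C)[Si](Cl)(c1ccccc1)c1ccccc1
Why: selective silylation, the bulky chlorosilane reacting at the primary C9 hydroxyl of the 1,3-diol far faster than at the hindered secondary C7 hydroxyl.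

Step 7
Reactants: 8 (1R,2R)-2-({[tert-butyl(diphenyl)silyl]oxy}methyl)-1-[(4S,5S)-5-{[(4-methoxybenzyl)oxy]methyl}-2,2-dimethyl-1,3-dioxolan-4-yl]but-3-en-1-ol
Product: 9 (1R,2R)-2-({[tert-butyl(diphenyl)silyl]oxy}methyl)-1-[(4S,5S)-5-{[(4-methoxybenzyl)oxy]methyl}-2,2-dimethyl-1,3-dioxolan-4-yl]butane-1,4-diol
Conditions: 9-borabicyclo[3.3.1]nonane (9-BBN, 2.5 equiv), THF, 0 °C to rt; then NaOH, H2O2, 0 °C
Reagents that add atoms: hydrogen peroxide, OO
Why: hydroboration–oxidation of the monosubstituted alkene with the hindered borane should place the hydroxyl on the terminal carbon C11 (anti-Markovnikov) without touching a stereocentre.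

Step 8
Reactants: 9 (1R,2R)-2-({[tert-butyl(diphenyl)silyl]oxy}methyl)-1-[(4S,5S)-5-{[(4-methoxybenzyl)oxy]methyl}-2,2-dimethyl-1,3-dioxolan-4-yl]butane-1,4-diol
Product: 11 (4R,5R)-4-({[tert-butyl(diphenyl)silyl]oxy}methyl)-5-[(4S,5S)-5-{[(4-methoxybenzyl)oxy]methyl}-2,2-dimethyl-1,3-dioxolan-4-yl]oxolan-2-one, via lactol 10 (not isolated)
Conditions: TEMPO (0.2 equiv), PhI(OAc)2 (2.5 equiv), CH2Cl2, rt
Reagents that add atoms: none
Why: oxoammonium (TEMPO) oxidation is selective for the primary C11 alcohol; the aldehyde is trapped by the C7 hydroxyl as the five-membered lactol, which is oxidised on to the γ-lactone that holds the C8 and C7 substituents cis.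

Step 9
Reactants: 12 (Z)-oct-2-en-1-ol
Product: 13 (Z)-1-bromooct-2-ene
Conditions: CBr4, PPh3, CH2Cl2, 0 °C
Reagents that add atoms: tetrabromomethane, BrC(Br)(Br)Br
Why: Appel bromination of the primary allylic alcohol goes by SN2 displacement of the oxyphosphonium group and should keep the Z geometry.

Step 10
Reactants: 11 (4R,5R)-4-({[tert-butyl(diphenyl)silyl]oxy}methyl)-5-[(4S,5S)-5-{[(4-methoxybenzyl)oxy]methyl}-2,2-dimethyl-1,3-dioxolan-4-yl]oxolan-2-one; 13 (Z)-1-bromooct-2-ene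
Product: 14 (3S,4R,5R)-4-({[tert-butyl(diphenyl)silyl]oxy}methyl)-5-[(4S,5S)-5-{[(4-methoxybenzyl)oxy]methyl}-2,2-dimethyl-1,3-dioxolan-4-yl]-3-[(2Z)-oct-2-en-1-yl]oxolan-2-one
Conditions: LiN(iPr)2 (1.1 equiv), THF, −78 °C; then 13, DMPU, −78 to −40 °C
Reagents that add atoms: none
Why: SN2 alkylation of the lithium enolate of the γ-lactone by the primary allylic bromide should attach C13–C20 at C12 on the face away from the two cis substituents; the configuration formed here is erased in the next step, so only the regiochemistry matters.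

Step 11
Reactants: 14 (3S,4R,5R)-4-({[tert-butyl(diphenyl)silyl]oxy}methyl)-5-[(4S,5S)-5-{[(4-methoxybenzyl)oxy]methyl}-2,2-dimethyl-1,3-dioxolan-4-yl]-3-[(2Z)-oct-2-en-1-yl]oxolan-2-one
Product: 15 (3S,4R,5R)-4-({[tert-butyl(diphenyl)silyl]oxy}methyl)-3-hydroxy-5-[(4S,5S)-5-{[(4-methoxybenzyl)oxy]methyl}-2,2-dimethyl-1,3-dioxolan-4-yl]-3-[(2Z)-oct-2-en-1-yl]oxolan-2-one
Conditions: KN(SiMe3)2 (1.3 equiv), THF, −78 °C; then 3-phenyl-2-(phenylsulfonyl)oxaziridine, −78 °C; aq. NH4Cl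
Reagents that add atoms: 3-phenyl-2-(phenylsulfonyl)oxaziridine, O=S(=O)(N1OC1c1ccccc1)c1ccccc1
Why: enolate hydroxylation with the N-sulfonyloxaziridine, the planar potassium enolate taking up oxygen on the face opposite the cis C8 and C7 substituents, which sets the quaternary C12 with the hydroxyl trans and the octenyl chain cis to them, as the target requires.

Step 12
Reactants: 15 (3S,4R,5R)-4-({[tert-butyl(diphenyl)silyl]oxy}methyl)-3-hydroxy-5-[(4S,5S)-5-{[(4-methoxybenzyl)oxy]methyl}-2,2-dimethyl-1,3-dioxolan-4-yl]-3-[(2Z)-oct-2-en-1-yl]oxolan-2-one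
Product: 16 (3S,4R,5R)-3-{[tert-butyl(dimethyl)silyl]oxy}-4-({[tert-butyl(diphenyl)silyl]oxy}methyl)-5-[(4S,5S)-5-{[(4-methoxybenzyl)oxy]methyl}-2,2-dimethyl-1,3-dioxolan-4-yl]-3-[(2Z)-oct-2-en-1-yl]oxolan-2-one
Conditions: TBSOTf, 2,6-lutidine, CH2Cl2, −20 to 0 °C
Reagents that add atoms: tert-butyldimethylsilyl trifluoromethanesulfonate, CC(C)(C)[Si](C)(C)OS(=O)(=O)C(F)(F)F
Why: silylation with a silyl triflate and a hindered pyridine base is the standard way to protect a tertiary hydroxyl, and the hydroxyl sits on the open face of the lactone.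

Step 13
Reactants: 16 (3S,4R,5R)-3-{[tert-butyl(dimethyl)silyl]oxy}-4-({[tert-butyl(diphenyl)silyl]oxy}methyl)-5-[(4S,5S)-5-{[(4-methoxybenzyl)oxy]methyl}-2,2-dimethyl-1,3-dioxolan-4-yl]-3-[(2Z)-oct-2-en-1-yl]oxolan-2-one
Product: 17 (3S,4R,5R)-3-{[tert-butyl(dimethyl)silyl]oxy}-4-({[tert-butyl(diphenyl)silyl]oxy}methyl)-5-[(4S,5S)-5-{[(4-methoxybenzyl)oxy]methyl}-2,2-dimethyl-1,3-dioxolan-4-yl]-3-[(2Z)-oct-2-en-1-yl]oxolan-2-ol (anomer mixture)
Conditions: iBu2AlH (1.2 equiv), CH2Cl2, −78 °C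
Reagents that add atoms: none
Why: partial reduction of a γ-lactone by the aluminium hydride at −78 °C stops at the tetrahedral aluminate and gives the stable five-membered lactol.

Step 14
Reactants: 17 lactol (anomer mixture); 18 dimethyl (1-diazo-2-oxopropyl)phosphonate (Ohira–Bestmann reagent)
Product: 19 12-O-TBS-9-O-TBDPS-5,6-O-isopropylidene-4-O-PMB derivative of (14Z)-1,2,3-trinor-9,10-secoprost-14-en-10-yne-4,5,6,7,9,12-hexol (C12 carries ethynyl C11≡C10H; 7-OH free)
Conditions: K2CO3, MeOH/THF, 0 °C to rt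
Reagents that add atoms: none
Why: Seyferth–Gilbert homologation, in which the small equilibrium amount of open hydroxy aldehyde reacts with the diazomethylphosphonate anion formed in situ and the resulting alkylidene carbene rearranges to the terminal alkyne (C11≡C10), the quaternary C12 being unable to epimerise.

Step 15
Reactants: 19 terminal alkyne with C4–OPMB and free 7-OH
Product: 20 12-O-TBS-9-O-TBDPS-5,6-O-isopropylidene derivative of (14Z)-1,2,3-trinor-9,10-secoprost-14-en-10-yne-4,5,6,7,9,12-hexol (4-OH and 7-OH free)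
Conditions: DDQ, CH2Cl2/pH 7 buffer, 0 °C to rt
Reagents that add atoms: none
Why: oxidative cleavage of the PMB ether by DDQ (hydride abstraction, then hydrolysis of the oxocarbenium ion) is selective for the electron-rich benzyl ether and leaves silyl ethers, acetonide, alkyne and Z-alkene alone.

Step 16
Reactants: 20 diol (4-OH and 7-OH free)
Product: 21 4-deoxy-4-iodo-12-O-TBS-9-O-TBDPS-5,6-O-isopropylidene derivative of (14Z)-1,2,3-trinor-9,10-secoprost-14-en-10-yne-5,6,7,9,12-pentol (7-OH free)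
Conditions: I2, PPh3, imidazole, CH2Cl2, 0 °C to rt
Reagents that add atoms: iodine, II
Why: Appel-type iodination through the alkoxyphosphonium salt is much faster at the primary C4 hydroxyl than at the hindered secondary C7 hydroxyl, and the trans-dioxolane keeps that hydroxyl from displacing the new iodide.

Step 17
Reactants: 21 iodo alcohol with 5,6-acetonide
Product: 23 5,6,7-tri-O-acetyl-4-deoxy-4-iodo-12-O-TBS-9-O-TBDPS derivative of (14Z)-1,2,3-trinor-9,10-secoprost-14-en-10-yne-5,6,7,9,12-pentol, via triol 22 (not isolated)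
Conditions: AcOH/H2O (4:1), 45 °C; evaporate; then Ac2O, pyridine, DMAP (cat.), 0 °C to rt
Reagents that add atoms: acetic anhydride, CC(=O)OC(C)=O
Why: acid hydrolysis of the isopropylidene acetal followed by DMAP-catalysed acetylation installs the three acetates before the ester chain exists, so no δ-lactone can form from a free C5 hydroxyl.

Step 18
Reactants: 23 triacetate iodide; 24 methyl acrylate
Product: 25 methyl (5S,6R,7R,8R,12S,14Z)-5,6,7-triacetoxy-12-{[tert-butyl(dimethyl)silyl]oxy}-9-{[tert-butyl(diphenyl)silyl]oxy}-9,10-secoprost-14-en-10-yn-1-oate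
Conditions: Bu3SnH (1.5 equiv, slow addition), AIBN (cat.), methyl acrylate (10 equiv), benzene, 80 °C
Reagents that add atoms: none
Why: Giese reaction, in which the stannyl radical abstracts iodine far faster than it adds to the alkyne or alkenes, the nucleophilic primary C4 radical adds to the acrylate and the adduct radical is reduced by the tin hydride, giving C3–C1 with the methyl ester in place; β-acetoxy radicals do not fragment.

Step 19
Reactants: 25 terminal alkyne ester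
Product: 26 methyl (5S,6R,7R,8R,12S,14Z)-5,6,7-triacetoxy-12-{[tert-butyl(dimethyl)silyl]oxy}-9-{[tert-butyl(diphenyl)silyl]oxy}-10-chloro-9,10-secoprost-14-en-10-yn-1-oate
Conditions: NCS (1.3 equiv), AgOAc (0.2 equiv), acetone, 45 °C, dark
Reagents that add atoms: N-chlorosuccinimide, O=C1CCC(=O)N1Cl
Why: silver-catalysed electrophilic halogenation of a terminal alkyne, the silver acetylide formed reversibly under nearly neutral conditions being chlorinated by NCS, so no strong base meets the acetates.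

Step 20
Reactants: 26 chloroalkyne with C9–OTBDPS
Product: 27 methyl (5S,6R,7R,8R,12S,14Z)-5,6,7-triacetoxy-12-{[tert-butyl(dimethyl)silyl]oxy}-10-chloro-9-hydroxy-9,10-secoprost-14-en-10-yn-1-oate
Conditions: HF·pyridine, pyridine, THF, 0 °C to rt
Reagents that add atoms: none
Why: fluoride-mediated desilylation, the primary TBDPS ether being cleaved by buffered HF·pyridine much faster than the congested tertiary TBS ether.

Step 21
Reactants: 27 primary alcohol
Product: 28 methyl (5S,6R,7R,8R,12S,14Z)-5,6,7-triacetoxy-12-{[tert-butyl(dimethyl)silyl]oxy}-10-chloro-9-oxo-9,10-secoprost-14-en-10-yn-1-oate (the 4-alkynal)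
Conditions: Dess–Martin periodinane, CH2Cl2, 0 °C to rt; used without storage
Reagents that add atoms: none
Why: Dess–Martin oxidation of the primary alcohol under non-basic conditions should give the aldehyde without eliminating the β-acetate or epimerising C8.

Step 22
Reactants: 28 methyl (5S,6R,7R,8R,12S,14Z)-5,6,7-triacetoxy-12-{[tert-butyl(dimethyl)silyl]oxy}-10-chloro-9-oxo-9,10-secoprost-14-en-10-yn-1-oate
Product: 29 methyl (5S,6R,7R,8R,12S,14Z)-5,6,7-triacetoxy-12-{[tert-butyl(dimethyl)silyl]oxy}-10-chloro-9-oxoprosta-10,14-dien-1-oate (12-O-TBS punaglandin 2)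
Conditions: [Rh(dppe)]2(BF4)2 (10 mol %; dppe = 1,2-bis(diphenylphosphino)ethane), acetone, 23 °C, argon
Reagents that add atoms: none
Why: Proposed new method: the cationic monovalent rhodium complex should add oxidatively into the C9 aldehyde C–H bond, transfer the hydride to C11 of the chloroalkyne, isomerise the first-formed cis alkenylrhodium through an η2-vinyl (carbene-like) form that the chlorine lone pair on C10 can stabilise, and reductively eliminate to join C9 to C10; the closest known reaction type is the [Rh(dppe)]2(BF4)2-catalysed trans-hydroacylation of 4-alkynals to cyclopent-2-enones, which tolerates a fully substituted oxygen-bearing C3 but has not been shown with a 1-chloroalkyne. The single ring (C8–C12) closes in a formally 5-endo-dig mode that only the net trans addition of hydrogen and acyl makes possible. No stereocentre is formed: C8 and C12 come in already set and the ring alkene has no geometry to control. The step needs chemoselectivity: ring closure has to outrun decarbonylation of the acylrhodium hydride, loss of the C7 acetate or epimerisation at C8, and insertion of rhodium into the C10–Cl bond. The quaternary C12 holds aldehyde and alkyne close together, the sp C–Cl bond is strong, and the neutral room-temperature medium leaves the β-acetoxy carbonyl alone. The Z-alkene is five atoms from the formyl carbon and could only close a six-membered ketone, which this catalyst does far more slowly.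

Step 23
Reactants: 29 12-O-TBS punaglandin 2
Product: 30 punaglandin 2, methyl (5S,6R,7R,8R,12S,14Z)-5,6,7-triacetoxy-10-chloro-12-hydroxy-9-oxoprosta-10,14-dien-1-oate
Conditions: 48% aq. HF, MeCN, 0 °C to rt
Reagents that add atoms: none
Why: acid-assisted fluoride cleavage of the tertiary silyl ether in a non-basic medium should spare the acetate β to the ketone and the chloroenone.

**Compound list**
1 | (4S,5S)-2,2-dimethyl-1,3-dioxolane-4,5-dimethanol (2,3-O-isopropylidene-L-threitol) | OC[C@@H]1OC(C)(C)O[C@H]1CO | starting material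
2 | [(4S,5S)-5-{[(4-methoxybenzyl)oxy]methyl}-2,2-dimethyl-1,3-dioxolan-4-yl]methanol | OC[C@@H]1OC(C)(C)O[C@H]1COCc2ccc(OC)cc2 | intermediate
3 | (4R,5S)-5-{[(4-methoxybenzyl)oxy]methyl}-2,2-dimethyl-1,3-dioxolane-4-carbaldehyde | O=C[C@@H]1OC(C)(C)O[C@H]1COCc2ccc(OC)cc2 | intermediate
4 | ethyl (2E)-3-[(4S,5S)-5-{[(4-methoxybenzyl)oxy]methyl}-2,2-dimethyl-1,3-dioxolan-4-yl]prop-2-enoate | CCOC(=O)/C=C/[C@@H]1OC(C)(C)O[C@H]1COCc2ccc(OC)cc2 | intermediate
5 | (2E)-3-[(4S,5S)-5-{[(4-methoxybenzyl)oxy]methyl}-2,2-dimethyl-1,3-dioxolan-4-yl]prop-2-en-1-ol | OC/C=C/[C@@H]1OC(C)(C)O[C@H]1COCc2ccc(OC)cc2 | intermediate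
6 | {(2S,3R)-3-[(4R,5S)-5-{[(4-methoxybenzyl)oxy]methyl}-2,2-dimethyl-1,3-dioxolan-4-yl]oxiran-2-yl}methanol | OC[C@@H]1O[C@H]1[C@@H]2OC(C)(C)O[C@H]2COCc3ccc(OC)cc3 | intermediate
7 | (1R,2R)-2-(hydroxymethyl)-1-[(4S,5S)-5-{[(4-methoxybenzyl)oxy]methyl}-2,2-dimethyl-1,3-dioxolan-4-yl]but-3-en-1-ol | C=C[C@H](CO)[C@@H](O)[C@@H]1OC(C)(C)O[C@H]1COCc2ccc(OC)cc2 | intermediate
8 | (1R,2R)-2-({[tert-butyl(diphenyl)silyl]oxy}methyl)-1-[(4S,5S)-5-{[(4-methoxybenzyl)oxy]methyl}-2,2-dimethyl-1,3-dioxolan-4-yl]but-3-en-1-ol | C=C[C@H](CO[Si](c1ccccc1)(c2ccccc2)C(C)(C)C)[C@@H](O)[C@@H]3OC(C)(C)O[C@H]3COCc4ccc(OC)cc4 | intermediate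
9 | (1R,2R)-2-({[tert-butyl(diphenyl)silyl]oxy}methyl)-1-[(4S,5S)-5-{[(4-methoxybenzyl)oxy]methyl}-2,2-dimethyl-1,3-dioxolan-4-yl]butane-1,4-diol | OCC[C@H](CO[Si](c1ccccc1)(c2ccccc2)C(C)(C)C)[C@@H](O)[C@@H]3OC(C)(C)O[C@H]3COCc4ccc(OC)cc4 | intermediate
10 | (4R,5R)-4-({[tert-butyl(diphenyl)silyl]oxy}methyl)-5-[(4S,5S)-5-{[(4-methoxybenzyl)oxy]methyl}-2,2-dimethyl-1,3-dioxolan-4-yl]oxolan-2-ol (anomer mixture) | OC1C[C@H](CO[Si](c2ccccc2)(c3ccccc3)C(C)(C)C)[C@@H](O1)[C@@H]4OC(C)(C)O[C@H]4COCc5ccc(OC)cc5 | intermediate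
11 | (4R,5R)-4-({[tert-butyl(diphenyl)silyl]oxy}methyl)-5-[(4S,5S)-5-{[(4-methoxybenzyl)oxy]methyl}-2,2-dimethyl-1,3-dioxolan-4-yl]oxolan-2-one | O=C1C[C@H](CO[Si](c2ccccc2)(c3ccccc3)C(C)(C)C)[C@@H](O1)[C@@H]4OC(C)(C)O[C@H]4COCc5ccc(OC)cc5 | intermediate
12 | (Z)-oct-2-en-1-ol | CCCCC/C=C\CO | starting material
13 | (Z)-1-bromooct-2-ene | CCCCC/C=C\CBr | intermediate
14 | (3S,4R,5R)-4-({[tert-butyl(diphenyl)silyl]oxy}methyl)-5-[(4S,5S)-5-{[(4-methoxybenzyl)oxy]methyl}-2,2-dimethyl-1,3-dioxolan-4-yl]-3-[(2Z)-oct-2-en-1-yl]oxolan-2-one | CCCCC/C=C\C[C@@H]1C(=O)O[C@H]([C@H]1CO[Si](c2ccccc2)(c3ccccc3)C(C)(C)C)[C@@H]4OC(C)(C)O[C@H]4COCc5ccc(OC)cc5 | intermediate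
15 | (3S,4R,5R)-4-({[tert-butyl(diphenyl)silyl]oxy}methyl)-3-hydroxy-5-[(4S,5S)-5-{[(4-methoxybenzyl)oxy]methyl}-2,2-dimethyl-1,3-dioxolan-4-yl]-3-[(2Z)-oct-2-en-1-yl]oxolan-2-one | CCCCC/C=C\C[C@@]1(O)C(=O)O[C@H]([C@H]1CO[Si](c2ccccc2)(c3ccccc3)C(C)(C)C)[C@@H]4OC(C)(C)O[C@H]4COCc5ccc(OC)cc5 | intermediate
16 | (3S,4R,5R)-3-{[tert-butyl(dimethyl)silyl]oxy}-4-({[tert-butyl(diphenyl)silyl]oxy}methyl)-5-[(4S,5S)-5-{[(4-methoxybenzyl)oxy]methyl}-2,2-dimethyl-1,3-dioxolan-4-yl]-3-[(2Z)-oct-2-en-1-yl]oxolan-2-one | CCCCC/C=C\C[C@@]1(O[Si](C)(C)C(C)(C)C)C(=O)O[C@H]([C@H]1CO[Si](c2ccccc2)(c3ccccc3)C(C)(C)C)[C@@H]4OC(C)(C)O[C@H]4COCc5ccc(OC)cc5 | intermediate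
17 | (3S,4R,5R)-3-{[tert-butyl(dimethyl)silyl]oxy}-4-({[tert-butyl(diphenyl)silyl]oxy}methyl)-5-[(4S,5S)-5-{[(4-methoxybenzyl)oxy]methyl}-2,2-dimethyl-1,3-dioxolan-4-yl]-3-[(2Z)-oct-2-en-1-yl]oxolan-2-ol (anomer mixture) | CCCCC/C=C\C[C@@]1(O[Si](C)(C)C(C)(C)C)C(O)O[C@H]([C@H]1CO[Si](c2ccccc2)(c3ccccc3)C(C)(C)C)[C@@H]4OC(C)(C)O[C@H]4COCc5ccc(OC)cc5 | intermediate
18 | dimethyl (1-diazo-2-oxopropyl)phosphonate | COP(=O)(OC)C(=[N+]=[N-])C(C)=O | starting material
19 | 12-O-TBS-9-O-TBDPS-5,6-O-isopropylidene-4-O-PMB derivative of (14Z)-1,2,3-trinor-9,10-secoprost-14-en-10-yne-4,5,6,7,9,12-hexol (7-OH free; stereocentres as in 30) | CCCCC/C=C\C[C@@](O[Si](C)(C)C(C)(C)C)(C#C)[C@H](CO[Si](c1ccccc1)(c2ccccc2)C(C)(C)C)[C@@H](O)[C@@H]3OC(C)(C)O[C@H]3COCc4ccc(OC)cc4 | intermediate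
20 | 12-O-TBS-9-O-TBDPS-5,6-O-isopropylidene derivative of the same hexol (4-OH and 7-OH free) | CCCCC/C=C\C[C@@](O[Si](C)(C)C(C)(C)C)(C#C)[C@H](CO[Si](c1ccccc1)(c2ccccc2)C(C)(C)C)[C@@H](O)[C@@H]3OC(C)(C)O[C@H]3CO | intermediate
21 | 4-deoxy-4-iodo-12-O-TBS-9-O-TBDPS-5,6-O-isopropylidene derivative of (14Z)-1,2,3-trinor-9,10-secoprost-14-en-10-yne-5,6,7,9,12-pentol (7-OH free) | CCCCC/C=C\C[C@@](O[Si](C)(C)C(C)(C)C)(C#C)[C@H](CO[Si](c1ccccc1)(c2ccccc2)C(C)(C)C)[C@@H](O)[C@@H]3OC(C)(C)O[C@H]3CI | intermediate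
22 | 4-deoxy-4-iodo-12-O-TBS-9-O-TBDPS derivative of the same pentol (5-, 6- and 7-OH free) | CCCCC/C=C\C[C@@](O[Si](C)(C)C(C)(C)C)(C#C)[C@H](CO[Si](c1ccccc1)(c2ccccc2)C(C)(C)C)[C@@H](O)[C@H](O)[C@H](CI)O | intermediate
23 | 5,6,7-tri-O-acetyl-4-deoxy-4-iodo-12-O-TBS-9-O-TBDPS derivative of the same pentol | CCCCC/C=C\C[C@@](O[Si](C)(C)C(C)(C)C)(C#C)[C@H](CO[Si](c1ccccc1)(c2ccccc2)C(C)(C)C)[C@@H](OC(C)=O)[C@H](OC(C)=O)[C@H](CI)OC(C)=O | intermediate
24 | methyl acrylate | C=CC(=O)OC | starting material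
25 | methyl (5S,6R,7R,8R,12S,14Z)-5,6,7-triacetoxy-12-{[tert-butyl(dimethyl)silyl]oxy}-9-{[tert-butyl(diphenyl)silyl]oxy}-9,10-secoprost-14-en-10-yn-1-oate | CCCCC/C=C\C[C@@](O[Si](C)(C)C(C)(C)C)(C#C)[C@H](CO[Si](c1ccccc1)(c2ccccc2)C(C)(C)C)[C@@H](OC(C)=O)[C@H](OC(C)=O)[C@H](CCCC(=O)OC)OC(C)=O | intermediate
26 | methyl (5S,6R,7R,8R,12S,14Z)-5,6,7-triacetoxy-12-{[tert-butyl(dimethyl)silyl]oxy}-9-{[tert-butyl(diphenyl)silyl]oxy}-10-chloro-9,10-secoprost-14-en-10-yn-1-oate | CCCCC/C=C\C[C@@](O[Si](C)(C)C(C)(C)C)(C#CCl)[C@H](CO[Si](c1ccccc1)(c2ccccc2)C(C)(C)C)[C@@H](OC(C)=O)[C@H](OC(C)=O)[C@H](CCCC(=O)OC)OC(C)=O | intermediate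
27 | methyl (5S,6R,7R,8R,12S,14Z)-5,6,7-triacetoxy-12-{[tert-butyl(dimethyl)silyl]oxy}-10-chloro-9-hydroxy-9,10-secoprost-14-en-10-yn-1-oate | CCCCC/C=C\C[C@@](O[Si](C)(C)C(C)(C)C)(C#CCl)[C@H](CO)[C@@H](OC(C)=O)[C@H](OC(C)=O)[C@H](CCCC(=O)OC)OC(C)=O | intermediate
28 | methyl (5S,6R,7R,8R,12S,14Z)-5,6,7-triacetoxy-12-{[tert-butyl(dimethyl)silyl]oxy}-10-chloro-9-oxo-9,10-secoprost-14-en-10-yn-1-oate | CCCCC/C=C\C[C@@](O[Si](C)(C)C(C)(C)C)(C#CCl)[C@H](C=O)[C@@H](OC(C)=O)[C@H](OC(C)=O)[C@H](CCCC(=O)OC)OC(C)=O | intermediate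
29 | methyl (5S,6R,7R,8R,12S,14Z)-5,6,7-triacetoxy-12-{[tert-butyl(dimethyl)silyl]oxy}-10-chloro-9-oxoprosta-10,14-dien-1-oate (12-O-TBS punaglandin 2) | CCCCC/C=C\C[C@@]1(O[Si](C)(C)C(C)(C)C)C=C(Cl)C(=O)[C@@H]1[C@@H](OC(C)=O)[C@H](OC(C)=O)[C@H](CCCC(=O)OC)OC(C)=O | intermediate
30 | punaglandin 2, methyl (5S,6R,7R,8R,12S,14Z)-5,6,7-triacetoxy-10-chloro-12-hydroxy-9-oxoprosta-10,14-dien-1-oate | CCCCC/C=C\C[C@@]1(O)C=C(Cl)C(=O)[C@@H]1[C@@H](OC(C)=O)[C@H](OC(C)=O)[C@H](CCCC(=O)OC)OC(C)=O | target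

**Step count and risks**
Total: 23 steps. Longest linear sequence: 22 steps (1 → 30 through steps 1–8 and 10–23); step 9 is a one-step side branch.

Steps most likely to fail:

1. Step 22 (the step proposed beyond precedent). The acylrhodium hydride may decarbonylate, the metal may insert into the C–Cl bond, or the chlorinated alkenylrhodium may fail to isomerise from cis to trans, so that no ring closes. The fallback uses known reactions only, sets out from 25 and comes back at 29. Silver-catalysed iodination (N-iodosuccinimide, AgNO3 cat., acetone) should give iodoalkyne F1. Diimide from 2-nitrobenzenesulfonylhydrazide and Et3N should reduce it cis to (Z)-vinyl iodide F2. HF·pyridine should then free the C9 hydroxyl to give alcohol F3, and Dess–Martin oxidation should give aldehyde F4. An intramolecular Nozaki–Hiyama–Kishi reaction (CrCl2, NiCl2 cat., DMF) should join C10 to C9 and give cyclopentenol F5, which Dess–Martin periodinane should oxidise to enone F6. α-Chlorination of the enone with PhICl2 in pyridine (conjugate addition of pyridine, chlorination of the enolate, elimination) should then give 29; selectivity over the Z-alkene is the weak point of this last operation.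

2. Step 14. The congested lactol may open too slowly for the homologation, and under the basic methanolic conditions the tertiary silyl group may migrate to the freed C7 oxygen. The fallback sets out from 17 and comes back at 19. A Wittig reaction with Ph3P=CHCl (from (chloromethyl)triphenylphosphonium chloride and KN(SiMe3)2, THF, −78 to 0 °C) should open the lactol to chloroalkene F7. Excess LiN(iPr)2 at −78 °C should then eliminate HCl, and protonation of the acetylide on work-up should give 19 without any methanolic base.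

3. Step 23. The hindered tertiary silyl ether may be cleaved only under forcing conditions, under which the C7 acetate β to the ketone can be lost by elimination. The fallback sets out from 26 and comes back at 30; it moves the difficult desilylation to a stage without the sensitive enone. Prolonged aq. HF in MeCN should remove both silyl groups to give diol F8. Dess–Martin periodinane should oxidise only the primary hydroxyl to give hydroxy aldehyde F9. 1-(Trimethylsilyl)imidazole should give trimethylsilyl ether F10. The ring closure of step 22 on F10 should give 12-O-trimethylsilyl punaglandin 2 F11, and buffered HF·pyridine at 0 °C should release 30 under much milder conditions.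

**Further compounds**
F1 | step 22 | 10-iodo analogue of 25 (iodoalkyne at C10) | CCCCC/C=C\C[C@@](O[Si](C)(C)C(C)(C)C)(C#CI)[C@H](CO[Si](c1ccccc1)(c2ccccc2)C(C)(C)C)[C@@H](OC(C)=O)[C@H](OC(C)=O)[C@H](CCCC(=O)OC)OC(C)=O
F2 | step 22 | (10Z)-vinyl iodide from F1 (C10 iodide cis to C12) | CCCCC/C=C\C[C@@](O[Si](C)(C)C(C)(C)C)(/C=C\I)[C@H](CO[Si](c1ccccc1)(c2ccccc2)C(C)(C)C)[C@@H](OC(C)=O)[C@H](OC(C)=O)[C@H](CCCC(=O)OC)OC(C)=O
F3 | step 22 | 9-hydroxy (10Z)-vinyl iodide | CCCCC/C=C\C[C@@](O[Si](C)(C)C(C)(C)C)(/C=C\I)[C@H](CO)[C@@H](OC(C)=O)[C@H](OC(C)=O)[C@H](CCCC(=O)OC)OC(C)=O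
F4 | step 22 | 9-oxo (10Z)-vinyl iodide | CCCCC/C=C\C[C@@](O[Si](C)(C)C(C)(C)C)(/C=C\I)[C@H](C=O)[C@@H](OC(C)=O)[C@H](OC(C)=O)[C@H](CCCC(=O)OC)OC(C)=O
F5 | step 22 | 10-deschloro-9-hydroxy analogue of 29 (cyclopent-2-en-1-ol; C9 epimers) | CCCCC/C=C\C[C@@]1(O[Si](C)(C)C(C)(C)C)C=CC(O)[C@@H]1[C@@H](OC(C)=O)[C@H](OC(C)=O)[C@H](CCCC(=O)OC)OC(C)=O
F6 | step 22 | 10-deschloro analogue of 29 (cyclopent-2-enone) | CCCCC/C=C\C[C@@]1(O[Si](C)(C)C(C)(C)C)C=CC(=O)[C@@H]1[C@@H](OC(C)=O)[C@H](OC(C)=O)[C@H](CCCC(=O)OC)OC(C)=O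
F7 | step 14 | chloroalkene from 17 (C12–CH=CHCl, E/Z mixture; 7-OH free) | CCCCC/C=C\C[C@@](O[Si](C)(C)C(C)(C)C)(C=CCl)[C@H](CO[Si](c1ccccc1)(c2ccccc2)C(C)(C)C)[C@@H](O)[C@@H]3OC(C)(C)O[C@H]3COCc4ccc(OC)cc4
F8 | step 23 | 9,12-diol from 26 (both silyl groups removed) | CCCCC/C=C\C[C@@](O)(C#CCl)[C@H](CO)[C@@H](OC(C)=O)[C@H](OC(C)=O)[C@H](CCCC(=O)OC)OC(C)=O
F9 | step 23 | 12-hydroxy-9-oxo chloroalkynal | CCCCC/C=C\C[C@@](O)(C#CCl)[C@H](C=O)[C@@H](OC(C)=O)[C@H](OC(C)=O)[C@H](CCCC(=O)OC)OC(C)=O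
F10 | step 23 | 12-O-trimethylsilyl analogue of 28 | CCCCC/C=C\C[C@@](O[Si](C)(C)C)(C#CCl)[C@H](C=O)[C@@H](OC(C)=O)[C@H](OC(C)=O)[C@H](CCCC(=O)OC)OC(C)=O
F11 | step 23 | 12-O-trimethylsilyl punaglandin 2 | CCCCC/C=C\C[C@@]1(O[Si](C)(C)C)C=C(Cl)C(=O)[C@@H]1[C@@H](OC(C)=O)[C@H](OC(C)=O)[C@H](CCCC(=O)OC)OC(C)=O
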